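**Retrosynthetic overview**

- The target is an oxolane, O1–C2(aryl)–C3(CH2OH)–C4(CH(OH)aryl)–C5H2. The last steps take it from a cis-fused 4,8-diaryl-3,7-dioxabicyclo[3.3.0]octan-2-one: the lactone C=O becomes the CH2OH on C3 and the lactone C–O becomes the carbinol on C4, so the temporary lactone locks the 3,4-cis relationship.
- The oxolane is cut at O1–C2 and C3–C4. O1–C5–C4 plus the exocyclic carbinol carbon on C4 is an allyl alkoxide, i.e. a racemic 2-(1-arylvinyl)oxirane opened by zerovalent palladium. C2–C3, with the aryl on C2 and a one-carbon branch on C3, is an arylidene malonate.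
- Enabling feature: C4 becomes an allylic carbon once its carbinol carbon is written as C(aryl)=CH2, and C3 can carry a second ester. One stereoconvergent, strain-releasing [3+2] event then makes both bonds, the only ring of the target and the C2 and C4 stereocentres.
- Ring order: oxolane first (step 4), temporary γ-lactone second (step 6). The extra methylene, the extra ester and the lactone are removed in steps 5, 7 and 8.
- The vinyl oxirane comes in one step from an aryl iodide and buta-2,3-dien-1-ol; the acceptor comes from O-benzylvanillin and dimethyl malonate.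

Key step: step 4

Step 4 is written for the ligand enantiomer that gives the (4R) product; a pilot run identifies it.

**Step 1**
Reactants: 1 4-iodo-2-methoxyphenol
Product: 2 1-(benzyloxy)-4-iodo-2-methoxybenzene
Conditions: BnBr, K2CO3, DMF, rt to 50 °C
Reagents that add atoms: benzyl bromide, BrCc1ccccc1
Why: Williamson etherification of the phenoxide with benzyl bromide should proceed cleanly; no stereocentre is formed.

**Step 2**
Reactants: 2 1-(benzyloxy)-4-iodo-2-methoxybenzene, 3 buta-2,3-dien-1-ol
Product: 4 rac-2-{1-[4-(benzyloxy)-3-methoxyphenyl]ethenyl}oxirane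
Conditions: Pd(PPh3)4 (5 mol %), K2CO3, DMF, 60 °C
Reagents that add atoms: none
Why: Palladium-catalysed coupling–cyclisation of a 2,3-allenol with an aryl iodide (oxidative addition, carbopalladation with aryl delivery to the central allene carbon, then attack of the alkoxide on the adjacent π-allyl terminus) should give the vinyl oxirane; its stereocentre forms racemic, which is all that step 4 needs.

**Step 3**
Reactants: 5 4-(benzyloxy)-3-methoxybenzaldehyde, 6 dimethyl malonate
Product: 7 dimethyl 2-{[4-(benzyloxy)-3-methoxyphenyl]methylidene}propanedioate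
Conditions: piperidine (10 mol %), AcOH (10 mol %), toluene, reflux, Dean–Stark
Reagents that add atoms: none
Why: Knoevenagel condensation with azeotropic removal of water should give the arylidene malonate; no stereocentre is formed.

**Step 4**
Reactants: 4 rac-2-{1-[4-(benzyloxy)-3-methoxyphenyl]ethenyl}oxirane, 7 dimethyl 2-{[4-(benzyloxy)-3-methoxyphenyl]methylidene}propanedioate
Product: 8 dimethyl (2R,4R)-2-[4-(benzyloxy)-3-methoxyphenyl]-4-{1-[4-(benzyloxy)-3-methoxyphenyl]ethenyl}oxolane-3,3-dicarboxylate (2,4-trans)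
Conditions: Pd2(dba)3·CHCl3 (2.5 mol %), DACH-phenyl bisphosphine ligand [trans-N,N'-bis(2-(diphenylphosphanyl)benzoyl)cyclohexane-1,2-diamine] (7.5 mol %, the enantiomer that gives the (4R) product), CH2Cl2, rt; 4 added over several hours to 7 (1.3 equiv)
Reagents that add atoms: none
Why: Zerovalent palladium opens the strained oxirane of rac-4 by ionisation to a zwitterionic 2-aryl-π-allylpalladium alkoxide, whose alkoxide adds reversibly to the benzylidene carbon of 7 (oxa-Michael, O1–C2 bond) before the malonate carbanion attacks the substituted allyl terminus anti to palladium (C3–C4 bond). The closest known reaction type is the palladium-catalysed asymmetric formal [3+2] cycloaddition of racemic vinyl oxiranes with doubly activated alkenes. The oxolane closes in a 5-exo allylic alkylation; attack at the CH2 terminus would need a seven-membered ring. C4 is set by the ligand in a dynamic kinetic asymmetric transformation: the diastereomeric π-allyl complexes from the two enantiomers of 4 interconvert by η3–η1–η3 slippage through the unsubstituted CH2 terminus faster than they cyclise, so both enantiomers should converge on (4R). C2 is set under Curtin–Hammett conditions, because only ring closure is irreversible: in the envelope transition state the planar malonate keeps the C2–H in its plane (A1,3 strain), the C2 aryl group is pseudo-equatorial and the bulky palladium-bound 1-arylvinyl unit should take the opposite ring face, where it lies over one ester and the C2–H instead of between both esters, which leads to the 2,4-trans isomer; this trans preference is the least secure element and any cis isomer would be removed by chromatography. The step needs branched regioselectivity, allyl-face selection and trans diastereoselection; the five-membered tether, the chiral pocket of the ligand and the 2-aryl group on the allyl unit are the securing elements, and slow addition of 4 to an excess of 7 should keep the zwitterion from isomerising or oligomerising before capture.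

**Step 5**
Reactants: 8 dimethyl (2R,4R)-2-[4-(benzyloxy)-3-methoxyphenyl]-4-{1-[4-(benzyloxy)-3-methoxyphenyl]ethenyl}oxolane-3,3-dicarboxylate
Product: 10 dimethyl (2R,4R)-4-[4-(benzyloxy)-3-methoxybenzoyl]-2-[4-(benzyloxy)-3-methoxyphenyl]oxolane-3,3-dicarboxylate, via secondary ozonide 9 (not isolated)
Conditions: O3, CH2Cl2, −78 °C (Sudan Red 7B end point); then Me2S, −78 °C to rt
Reagents that add atoms: ozone, [O-][O+]=O
Why: Ozonolysis should cleave the electron-rich 1,1-disubstituted styrene bond much faster than it attacks the alkoxyarenes or benzyl ethers, and reduction of the ozonide with Me2S gives the aryl ketone and formaldehyde; no stereocentre is touched, and the β-alkoxy ketone is kept neutral and cold and used crude so that C4 does not epimerise.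

**Step 6**
Reactants: 10 dimethyl (2R,4R)-4-[4-(benzyloxy)-3-methoxybenzoyl]-2-[4-(benzyloxy)-3-methoxyphenyl]oxolane-3,3-dicarboxylate
Product: 12 methyl (1S,4S,5R,8R)-4,8-bis[4-(benzyloxy)-3-methoxyphenyl]-2-oxo-3,7-dioxabicyclo[3.3.0]octane-1-carboxylate, via hydroxy diester 11 (not isolated)
Conditions: Zn(BH4)2, Et2O/THF, −30 to 0 °C; sat. aq. NH4Cl; then DBU (0.2 equiv), CH2Cl2, rt
Reagents that add atoms: none
Why: Chelation-assisted Felkin–Anh reduction (zinc bridging the ketone oxygen and the ring oxygen, hydride arriving anti to the quaternary C3) should give the (S)-carbinol, and base-catalysed lactonisation can only reach the ester cis to the carbinol side chain, which gives the cis-fused γ-lactone with the new aryl group on the convex face.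

**Step 7**
Reactants: 12 methyl (1S,4S,5R,8R)-4,8-bis[4-(benzyloxy)-3-methoxyphenyl]-2-oxo-3,7-dioxabicyclo[3.3.0]octane-1-carboxylate
Product: 13 (1S,4S,5R,8S)-4,8-bis[4-(benzyloxy)-3-methoxyphenyl]-3,7-dioxabicyclo[3.3.0]octan-2-one
Conditions: LiCl, H2O, DMSO, 130 °C
Reagents that add atoms: none
Why: Krapcho dealkoxycarbonylation (chloride demethylation, loss of CO2, protonation of the lactone enolate) should remove the angular ester, and protonation at the ring-fusion carbon can only give the cis-fused bicycle, which sets C1 so that the future CH2OH is cis to the C4 side chain and trans to the C2 aryl group of the oxolane.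

**Step 8**
Reactants: 13 (1S,4S,5R,8S)-4,8-bis[4-(benzyloxy)-3-methoxyphenyl]-3,7-dioxabicyclo[3.3.0]octan-2-one
Product: 14 (S)-[4-(benzyloxy)-3-methoxyphenyl]{(3R,4R,5S)-5-[4-(benzyloxy)-3-methoxyphenyl]-4-(hydroxymethyl)oxolan-3-yl}methanol
Conditions: LiAlH4, THF, 0 °C to rt; Fieser work-up
Reagents that add atoms: none
Why: LiAlH4 reduction of the γ-lactone should give the 1,4-diol (primary alcohol from the carbonyl carbon, benzylic carbinol from the alkyl oxygen) without touching any stereocentre or the benzyl ethers.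

**Step 9**
Reactants: 14 (S)-[4-(benzyloxy)-3-methoxyphenyl]{(3R,4R,5S)-5-[4-(benzyloxy)-3-methoxyphenyl]-4-(hydroxymethyl)oxolan-3-yl}methanol
Product: 15 (S)-(4-hydroxy-3-methoxyphenyl)[(3R,4R,5S)-5-(4-hydroxy-3-methoxyphenyl)-4-(hydroxymethyl)oxolan-3-yl]methanol
Conditions: H2 (1 atm), 10% Pd/C, EtOAc, rt; stopped when debenzylation is complete
Reagents that add atoms: none
Why: Hydrogenolysis of the two aryl benzyl ethers under neutral conditions should be faster than cleavage of the benzylic alcohol or the benzylic oxolane C–O bond, which need acid or long exposure; no stereocentre is touched.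

**Compound list**

1 | 4-iodo-2-methoxyphenol | COc1cc(I)ccc1O | starting material
2 | 1-(benzyloxy)-4-iodo-2-methoxybenzene | COc1cc(I)ccc1OCc1ccccc1 | intermediate
3 | buta-2,3-dien-1-ol | C=C=CCO | starting material
4 | rac-2-{1-[4-(benzyloxy)-3-methoxyphenyl]ethenyl}oxirane | C=C(c1ccc(OCc2ccccc2)c(OC)c1)C1CO1 | intermediate
5 | 4-(benzyloxy)-3-methoxybenzaldehyde | COc1cc(C=O)ccc1OCc1ccccc1 | starting material
6 | dimethyl malonate | COC(=O)CC(=O)OC | starting material
7 | dimethyl 2-{[4-(benzyloxy)-3-methoxyphenyl]methylidene}propanedioate | COC(=O)C(=Cc1ccc(OCc2ccccc2)c(OC)c1)C(=O)OC | intermediate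
8 | dimethyl (2R,4R)-2-[4-(benzyloxy)-3-methoxyphenyl]-4-{1-[4-(benzyloxy)-3-methoxyphenyl]ethenyl}oxolane-3,3-dicarboxylate | C=C(c1ccc(OCc2ccccc2)c(OC)c1)[C@H]1CO[C@H](c2ccc(OCc3ccccc3)c(OC)c2)C1(C(=O)OC)C(=O)OC | intermediate
9 | secondary ozonide of 8, dimethyl (2R,4R)-2-[4-(benzyloxy)-3-methoxyphenyl]-4-{3-[4-(benzyloxy)-3-methoxyphenyl]-1,2,4-trioxolan-3-yl}oxolane-3,3-dicarboxylate (not isolated; both epimers at the trioxolane carbon) | O1COOC1(c1ccc(OCc2ccccc2)c(OC)c1)[C@H]1CO[C@H](c2ccc(OCc3ccccc3)c(OC)c2)C1(C(=O)OC)C(=O)OC | intermediate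
10 | dimethyl (2R,4R)-4-[4-(benzyloxy)-3-methoxybenzoyl]-2-[4-(benzyloxy)-3-methoxyphenyl]oxolane-3,3-dicarboxylate | O=C(c1ccc(OCc2ccccc2)c(OC)c1)[C@H]1CO[C@H](c2ccc(OCc3ccccc3)c(OC)c2)C1(C(=O)OC)C(=O)OC | intermediate
11 | dimethyl (2R,4R)-2-[4-(benzyloxy)-3-methoxyphenyl]-4-{(S)-[4-(benzyloxy)-3-methoxyphenyl](hydroxy)methyl}oxolane-3,3-dicarboxylate (not isolated) | O[C@H](c1ccc(OCc2ccccc2)c(OC)c1)[C@H]1CO[C@H](c2ccc(OCc3ccccc3)c(OC)c2)C1(C(=O)OC)C(=O)OC | intermediate
12 | methyl (1S,4S,5R,8R)-4,8-bis[4-(benzyloxy)-3-methoxyphenyl]-2-oxo-3,7-dioxabicyclo[3.3.0]octane-1-carboxylate (cis-fused, both aryl groups on the convex face) | COC(=O)[C@]12C(=O)O[C@H](c3ccc(OCc4ccccc4)c(OC)c3)[C@H]1CO[C@@H]2c1ccc(OCc2ccccc2)c(OC)c1 | intermediate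
13 | (1S,4S,5R,8S)-4,8-bis[4-(benzyloxy)-3-methoxyphenyl]-3,7-dioxabicyclo[3.3.0]octan-2-one (cis-fused, both aryl groups on the convex face) | O=C1O[C@H](c2ccc(OCc3ccccc3)c(OC)c2)[C@H]2CO[C@H](c3ccc(OCc4ccccc4)c(OC)c3)[C@@H]12 | intermediate
14 | (S)-[4-(benzyloxy)-3-methoxyphenyl]{(3R,4R,5S)-5-[4-(benzyloxy)-3-methoxyphenyl]-4-(hydroxymethyl)oxolan-3-yl}methanol | COc1cc([C@@H](O)[C@H]2CO[C@H](c3ccc(OCc4ccccc4)c(OC)c3)[C@H]2CO)ccc1OCc1ccccc1 | intermediate
15 | (S)-(4-hydroxy-3-methoxyphenyl)[(3R,4R,5S)-5-(4-hydroxy-3-methoxyphenyl)-4-(hydroxymethyl)oxolan-3-yl]methanol | COc1cc([C@@H](O)[C@H]2CO[C@H](c3ccc(O)c(OC)c3)[C@H]2CO)ccc1O | target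

**Step count and risks**

Total step count: 9. Longest linear sequence: 8 steps (steps 1, 2, 4, 5, 6, 7, 8, 9).

Steps most likely to fail:

1. Step 4. The zwitterionic π-allyl alkoxide may isomerise (β-hydride elimination to a dienol or enal) or oligomerise before it is captured, because the electron-rich arylidene malonate is only a weak oxa-Michael acceptor. Poor 2,4-cis/trans discrimination at ring closure is the second concern, and this fallback does not address it. The fallback sets out from 5 and uses a far more electrophilic cyclic acylal acceptor, which also replaces the later dealkoxycarbonylation. Knoevenagel condensation of 5 with Meldrum's acid should give 5-{[4-(benzyloxy)-3-methoxyphenyl]methylidene}-2,2-dimethyl-1,3-dioxane-4,6-dione F1. The same palladium-catalysed cycloaddition with 4 should give the spiro adduct (1R,4R)-1-[4-(benzyloxy)-3-methoxyphenyl]-4-{1-[4-(benzyloxy)-3-methoxyphenyl]ethenyl}-8,8-dimethyl-2,7,9-trioxaspiro[4.5]decane-6,10-dione F2. Ozonolysis (O3, then Me2S) passes through the secondary ozonide of the spiro adduct F3 to (1R,4R)-4-[4-(benzyloxy)-3-methoxybenzoyl]-1-[4-(benzyloxy)-3-methoxyphenyl]-8,8-dimethyl-2,7,9-trioxaspiro[4.5]decane-6,10-dione F4. Reduction with Zn(BH4)2 gives the (S)-carbinol (1R,4R)-1-[4-(benzyloxy)-3-methoxyphenyl]-4-{(S)-[4-(benzyloxy)-3-methoxyphenyl](hydroxy)methyl}-8,8-dimethyl-2,7,9-trioxaspiro[4.5]decane-6,10-dione F5. Its alkoxide opens the cis acylal carbonyl with loss of acetone to (1S,4S,5R,8R)-4,8-bis[4-(benzyloxy)-3-methoxyphenyl]-2-oxo-3,7-dioxabicyclo[3.3.0]octane-1-carboxylic acid F6. Warming F6 in toluene/pyridine should decarboxylate it, and the route is rejoined at 13.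

2. Step 2. The π-allyl intermediate may undergo β-hydride elimination to an enal or oxygen attack at the distal terminus (2,5-dihydrofuran), and zerovalent palladium may re-ionise the product. The fallback builds the oxirane without palladium and sets out from 5. Addition of CH2=CHMgBr should give rac-1-[4-(benzyloxy)-3-methoxyphenyl]prop-2-en-1-ol F7. Epoxidation with mCPBA/NaHCO3 gives [4-(benzyloxy)-3-methoxyphenyl](oxiran-2-yl)methanol F8. Dess–Martin oxidation gives rac-[4-(benzyloxy)-3-methoxyphenyl](oxiran-2-yl)methanone F9. Wittig methylenation (Ph3PCH3Br, KOtBu, THF) should then give 4, where the route is rejoined.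

3. Step 6. Hydride may arrive from the wrong carbonyl face if chelation does not operate, or the β-alkoxy ketone may open by β-elimination before it is reduced. The fallback replaces substrate control by catalyst control and sets out from 10. Asymmetric transfer hydrogenation with RuCl[(S,S)-TsDPEN](p-cymene) in HCO2H/Et3N (5:2), a non-basic medium, should give the (S)-carbinol 11, which is isolated this time. DBU-catalysed lactonisation then rejoins the route at 12.

**Further compounds**

F1 | step 4 | 5-{[4-(benzyloxy)-3-methoxyphenyl]methylidene}-2,2-dimethyl-1,3-dioxane-4,6-dione | COc1cc(C=C2C(=O)OC(C)(C)OC2=O)ccc1OCc1ccccc1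
F2 | step 4 | (1R,4R)-1-[4-(benzyloxy)-3-methoxyphenyl]-4-{1-[4-(benzyloxy)-3-methoxyphenyl]ethenyl}-8,8-dimethyl-2,7,9-trioxaspiro[4.5]decane-6,10-dione | C=C(c1ccc(OCc2ccccc2)c(OC)c1)[C@H]1CO[C@H](c2ccc(OCc3ccccc3)c(OC)c2)C12C(=O)OC(C)(C)OC2=O
F3 | step 4 | secondary ozonide of the spiro adduct (1,2,4-trioxolane at the former alkene, both epimers at the trioxolane carbon) | O1COOC1(c1ccc(OCc2ccccc2)c(OC)c1)[C@H]1CO[C@H](c2ccc(OCc3ccccc3)c(OC)c2)C12C(=O)OC(C)(C)OC2=O
F4 | step 4 | (1R,4R)-4-[4-(benzyloxy)-3-methoxybenzoyl]-1-[4-(benzyloxy)-3-methoxyphenyl]-8,8-dimethyl-2,7,9-trioxaspiro[4.5]decane-6,10-dione | O=C(c1ccc(OCc2ccccc2)c(OC)c1)[C@H]1CO[C@H](c2ccc(OCc3ccccc3)c(OC)c2)C12C(=O)OC(C)(C)OC2=O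
F5 | step 4 | (1R,4R)-1-[4-(benzyloxy)-3-methoxyphenyl]-4-{(S)-[4-(benzyloxy)-3-methoxyphenyl](hydroxy)methyl}-8,8-dimethyl-2,7,9-trioxaspiro[4.5]decane-6,10-dione | O[C@H](c1ccc(OCc2ccccc2)c(OC)c1)[C@H]1CO[C@H](c2ccc(OCc3ccccc3)c(OC)c2)C12C(=O)OC(C)(C)OC2=O
F6 | step 4 | (1S,4S,5R,8R)-4,8-bis[4-(benzyloxy)-3-methoxyphenyl]-2-oxo-3,7-dioxabicyclo[3.3.0]octane-1-carboxylic acid | OC(=O)[C@]12C(=O)O[C@H](c3ccc(OCc4ccccc4)c(OC)c3)[C@H]1CO[C@@H]2c1ccc(OCc2ccccc2)c(OC)c1
F7 | step 2 | rac-1-[4-(benzyloxy)-3-methoxyphenyl]prop-2-en-1-ol | C=CC(O)c1ccc(OCc2ccccc2)c(OC)c1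
F8 | step 2 | [4-(benzyloxy)-3-methoxyphenyl](oxiran-2-yl)methanol (racemic, both diastereomers) | OC(c1ccc(OCc2ccccc2)c(OC)c1)C1CO1
F9 | step 2 | rac-[4-(benzyloxy)-3-methoxyphenyl](oxiran-2-yl)methanone | O=C(c1ccc(OCc2ccccc2)c(OC)c1)C1CO1
F0 | step 6 | none | none
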